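Readings and results come from a simulation for an exercise; the scatter is artificial.

**The question.** The flasks below differ in temperature, and I want to know which holds the most product at the end, and what a falling substrate curve says about that.

| flask | substrate | partner | precatalyst | temperature | remark | time |
|---|---|---|---|---|---|---|
| Saturday's | 0.34 M | 0.67 equiv | 1.3 mol% | 15 °C | run made earlier |  |
| Monday's | 0.34 M | 1.5 equiv | 1.3 mol% | 48 °C | run made earlier |  |
| Thursday's | 0.68 M | 1 equiv | 1.3 mol% | 15 °C | run made earlier |  |
| north-east | 0.34 M | 1.00 equiv | 1.3 mol% | 40 °C |  | 8.0 h |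
| north | 0.34 M | 1.00 equiv | 1.3 mol% | 20 °C |  | 8.0 h |
| west | 0.34 M | 1.00 equiv | 1.3 mol% | 60 °C |  | 8.0 h |
| south-east | 0.34 M | 1.00 equiv | 1.3 mol% | 0 °C |  | 8.0 h |

| run | time / h | product / % | substrate / % |
|---|---|---|---|
| Saturday's | 2.50 | 2 | 99 |
| Saturday's | 5.00 | 4 | 94 |
| Saturday's | 10.0 | 2 | 90 |
| Saturday's | 15.0 | 7 | 84 |
| Monday's | 1.33 | 22 | 53 |
| Monday's | 2.50 | 48 | 31 |
| Monday's | 4.00 | 67 | 19 |
| Monday's | 5.00 | 77 | 10 |
| Thursday's | 1.33 | 3 | 99 |
| Thursday's | 3.00 | 3 | 97 |
| Thursday's | 6.00 | 9 | 87 |
| Thursday's | 15.0 | 31 | 59 |

(standard deviation of a reading: 1.5 percentage points)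

- the flask with the highest amount of product, in percent of the substrate charged ("all alike" if they lie within 1.5 percentage points) (north-east / north / west / south-east / all alike)
- final product, as a percentage of the substrate charged, in north-east
- final product, as a percentage of the substrate charged, in north
- final product, as a percentage of the substrate charged, in west
- final product, as a percentage of the substrate charged, in south-east

**Mean constant.** The curves bend, so I replace each by its mean: κ, the natural log of charged over left substrate, divided by time and by the starting partner concentration c, an apparent second-order constant. Saturday's run gives κ_S = 0.0510 /M/h. Thursday's run, at the same temperature, gives 0.0517 /M/h, but it differs from Saturday's run in substrate, partner and catalyst concentration at once, so this match doesn't prove the partner term, and dividing by c remains my assumption. Monday's run gives 0.903 /M/h at 48 °C.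

**Span factor.** Let G be the factor by which κ grows from Saturday's temperature to Monday's: 17.7. A flask lying a fraction f along that span has κ = κ_S·G^f, and substrate left is exp(−κct). West and south-east lie outside the span, so those two are extrapolations.

**My estimate.** Substrate lost is my ceiling on product: 99.9% in west, 70.6% in north-east, 19.3% in north and 3.69% in south-east. West leads. The mean has a known error: Thursday's run reads 0.0149 /M/h up to 3.00 h, less than its whole-run mean, so the start is late.

**The forecast.** It names west, with product of 85% in west, 52% in north-east, 7% in north and 1% in south-east. Its grounds: “Product lags substrate loss because an intermediate builds up”. These are product figures, while mine are ceilings.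

**The result.** West leads with 91.0%, then north-east 59.8%, north 9.37% and south-east 0.288%.

    substrate ⇌ dormant form (K = 0.620, k = 0.00250 /min, Ea = 95.0 kJ/mol, ΔH = −12.0 kJ/mol)
    partner + precatalyst → free catalyst + spent reagent (k = 0.0210 /M/min, Ea = 57.0 kJ/mol)
    partner + free catalyst → catalyst intermediate A (k = 1.20 /M/min, Ea = 65.0 kJ/mol)
    catalyst intermediate B ⇌ by-product + catalyst intermediate C (K = 2.00 M, k = 8.80 /min, Ea = 89.0 kJ/mol, ΔH = −90.0 kJ/mol)
    substrate + catalyst intermediate A ⇌ catalyst intermediate B (K = 35.0 /M, k = 2.80 /M/min, Ea = 44.0 kJ/mol, ΔH = −18.0 kJ/mol)
    catalyst intermediate C ⇌ free catalyst + product (K = 1.20 M, k = 26.0 /min, Ea = 79.0 kJ/mol, ΔH = −49.0 kJ/mol)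
    (constants at 40 °C)

**Watch the gap.** North-east lost 80.2% of its substrate against my 70.6%, yet it holds 59.8% product, and 20.2% stands as dormant form. A falling substrate curve therefore counts parked substrate too. West's yield rests in part on that parking being undone, because taking away the reverse step, dormant form to substrate, drops west from 91.0% to 27.9%. South-east's low figure is in part a matter of the time given, because ten times as long brings it from 0.288% to 19.5%.

**A neighbour.** For south-east repeated at 25 °C, G gives a ceiling of 28.2%. The computed flask keeps 68% substrate and holds 17.9% product beside 14.3% dormant form.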